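The C9–C10 bond carries the whole plan: the C9 carbinol sits next to C10 of the ring-cis C1=C10 acrylate, an α-(hydroxyalkyl)acrylate retron. The ten-membered carbocycle (C1–C10) is therefore closed by an intramolecular Ni/Cr (Nozaki–Hiyama–Kishi) addition of a (Z)-α-iodoacrylate to an α-acetoxy aldehyde, which in one operation forms the ring, the C9 stereocentre and the trisubstituted enoate. The precursor is an open-chain iodo-aldehyde that already carries the cis-fused α-methylene-γ-lactone (C6, C7, C11, C12, O) and the 4,5-epoxide. Only C8 is bought (D-glyceraldehyde acetonide): C6/C7 are relayed by an indium allylation, C4/C5 by a C6–OH-directed epoxidation and C9 by the ring closure.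

Key step: step 12

Remark: germacrane numbering is used throughout (C1–C10 ring carbons, C11–C13 lactone carbons, C14 the ester carbon on C10); compounds 1, 2, 5, 7 and 20 are taken as commercial.

Step 1
Reactants: 1 (R)-2,3-O-isopropylideneglyceraldehyde; 2 methyl acrylate
Product: 3 methyl 2-{[(4R)-2,2-dimethyl-1,3-dioxolan-4-yl](hydroxy)methyl}prop-2-enoate (both carbinol epimers)
Conditions: DABCO (0.5 equiv), dioxane/H2O 1:1, rt
Reagents that add atoms: none
Why: Morita–Baylis–Hillman reaction; the new carbinol centre (future C7) need not be controlled because it becomes sp2 in step 2, and the aqueous medium shortens the reaction so that the α-alkoxy aldehyde should not epimerise.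

Step 2
Reactants: 3 Baylis–Hillman alcohol
Product: 4 methyl (2Z)-2-(bromomethyl)-3-[(4S)-2,2-dimethyl-1,3-dioxolan-4-yl]prop-2-enoate
Conditions: NBS, Me2S, CH2Cl2, 0 °C to rt
Reagents that add atoms: N-bromosuccinimide, O=C1CCC(=O)N1Br
Why: SN2′ bromination of a Baylis–Hillman alcohol through its alkoxysulfonium salt (Corey–Kim type), which should give the (Z)-2-(bromomethyl)enoate under neutral conditions that leave the acetonide intact.

Step 3
Reactants: 5 neryl acetate
Product: 6 (2Z)-3-methyl-6-oxohex-2-en-1-yl acetate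
Conditions: O3, CH2Cl2/pyridine, −78 °C (Sudan III end point); then Me2S
Reagents that add atoms: ozone, [O-][O+]=O
Why: ozonolysis, selective for the remote electron-rich trisubstituted alkene because the 2,3-alkene is deactivated by the allylic acetate.

Step 4
Reactants: 6 aldehyde; 7 methyl (triphenylphosphoranylidene)acetate
Product: 9 methyl (2Z,6Z)-8-acetoxy-2-iodo-6-methylocta-2,6-dienoate, via iodo ylide 8 (not isolated)
Conditions: 7, NIS, CH2Cl2, −20 °C; then 6, −20 °C to rt
Reagents that add atoms: N-iodosuccinimide, O=C1CCC(=O)N1I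
Why: one-pot ylide iodination and Wittig olefination, which should give mainly the (Z)-α-iodo enoate (iodine cis to the chain).

Step 5
Reactants: 9 iodo enoate acetate
Product: 10 methyl (2Z,6Z)-8-hydroxy-2-iodo-6-methylocta-2,6-dienoate
Conditions: K2CO3 (cat.), MeOH, 0 °C
Reagents that add atoms: none
Why: base-catalysed transesterification (Zemplén type) removes the allylic acetate, and exchange at the methyl ester is degenerate in methanol.

Step 6
Reactants: 10 allylic alcohol
Product: 11 methyl (2Z,6Z)-2-iodo-6-methyl-8-oxoocta-2,6-dienoate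
Conditions: MnO2, CH2Cl2, rt (used at once)
Reagents that add atoms: none
Why: chemoselective allylic oxidation under neutral heterogeneous conditions, which should keep the (Z)-enal geometry as in the oxidation of nerol to neral.

Step 7
Reactants: 4 allyl bromide; 11 (Z)-enal
Product: 12 dimethyl (2Z,6Z,8S,9S)-9-[(4S)-2,2-dimethyl-1,3-dioxolan-4-yl]-8-hydroxy-2-iodo-6-methyl-10-methylideneundeca-2,6-dienedioate (germacrane 6S,7S,8S)
Conditions: In powder, THF/H2O 1:1, rt
Reagents that add atoms: none
Why: indium Barbier allylation; the (Z)-σ-allylindium should react through a Zimmerman–Traxler chair to give the 6,7-syn adduct (the cis-lactone precursor), and indium held on the O8 face by the dioxolane oxygen, with H8 rather than C9 eclipsing the C11–CH2In unit (A1,3 strain), should fix the absolute sense at C6 and C7.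

Step 8
Reactants: 12 allylic alcohol
Product: 13 dimethyl (2Z,6R,7S,8R,9S)-9-[(4S)-2,2-dimethyl-1,3-dioxolan-4-yl]-6,7-epoxy-8-hydroxy-2-iodo-6-methyl-10-methylideneundec-2-enedioate (germacrane 4R,5S,6R,7S,8S)
Conditions: mCPBA, NaHCO3, CH2Cl2, 0 °C
Reagents that add atoms: meta-chloroperbenzoic acid, OOC(=O)c1cccc(Cl)c1
Why: hydroxyl-directed (Henbest) epoxidation; A1,3 strain from the cis C3 methylene keeps H6 in the alkene plane and the C6–OH delivers the peracid to its own face (threo), which sets C4 and C5 as the cis-epoxide, while the two acrylate-type alkenes are too electron-poor to react.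

Step 9
Reactants: 13 epoxy hydroxy ester
Product: 15 methyl (2Z)-5-{(2R,3S)-3-[(2R,3R)-3-[(1S)-1,2-dihydroxyethyl]-4-methylidene-5-oxooxolan-2-yl]-2-methyloxiran-2-yl}-2-iodopent-2-enoate, via lactone acetonide 14 (not isolated)
Conditions: PPTS (cat.), toluene, 50 °C; then MeOH, rt to 40 °C
Reagents that add atoms: none
Why: acid-catalysed lactonisation of the γ-hydroxy ester (only C6–OH is free, so the 6,12-lactone forms) followed by transketalisation of the terminal acetonide to methanol, under a weak acid chosen to spare the epoxide.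

Step 10
Reactants: 15 diol
Product: 17 methyl (2Z)-5-{(2R,3S)-3-[(2R,3R)-3-[(1S)-1-acetoxy-2-hydroxyethyl]-4-methylidene-5-oxooxolan-2-yl]-2-methyloxiran-2-yl}-2-iodopent-2-enoate, via cyclic orthoacetate 16 (not isolated)
Conditions: MeC(OMe)3, PPTS (cat.), CH2Cl2, rt; then H2O, rt
Reagents that add atoms: trimethyl orthoacetate, CC(OC)(OC)OC; water, O
Why: regioselective monoacylation of a 1,2-diol through its cyclic orthoester, whose kinetic hydrolysis should open toward the primary oxygen and leave the acetate on the secondary C8 oxygen.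

Step 11
Reactants: 17 primary alcohol
Product: 18 methyl (2Z)-5-{(2R,3S)-3-[(2R,3S)-3-[(1S)-1-acetoxy-2-oxoethyl]-4-methylidene-5-oxooxolan-2-yl]-2-methyloxiran-2-yl}-2-iodopent-2-enoate
Conditions: Dess–Martin periodinane, NaHCO3, CH2Cl2, 0 °C to rt (used crude)
Reagents that add atoms: none
Why: Dess–Martin oxidation under buffered, non-basic conditions should give the α-acetoxy aldehyde without acetyl migration or epimerisation at C8.

Step 12
Reactants: 18 seco iodo-aldehyde
Product: 19 methyl (1(10)E,4R,5S,6R,7R,8S,9S)-8-acetoxy-4,5-epoxy-9-hydroxygermacra-1(10),11(13)-dien-12,6-olid-14-oate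
Conditions: CrCl2 (8 equiv), NiCl2 (cat.), degassed DMSO/THF, rt, slow addition to 2 mM
Reagents that add atoms: none
Why: Ni(0) inserts into the C10–I bond, the alkenylnickel transmetalates to Cr(III), and the α-chromio acrylate carbon C10 adds to the C9 aldehyde, closing the carbocycle C1–C10 by a 10-exo-trig carbonyl addition; the closest known reaction type is the Nozaki–Hiyama–Kishi macrocyclisation of vinyl iodides onto aldehydes, which forms medium rings and tolerates esters, epoxides and lactones. The ring-cis C1=C10 geometry is secured twice, by the (Z)-iodide (retention) and by the tether, which in a ten-membered ring can deliver C9 only to the C2 side of C10. The new C9 stereocentre is controlled by C8: with the C8–OAc bond antiperiplanar to the incoming C10 and the chromium-bound carbonyl oxygen turned to the outside of the forming ring, both oxygens lie pseudo-equatorial on the C7–C8–C9–C10 segment, so C10 should add to the Si face of C9 and give the 8,9-syn (9S) alcohol. The step needs this face selectivity, insertion into the only C–I bond, and ring closure in preference to oligomerisation; the cis-fused lactone at C6/C7 and the cis-epoxide at C4/C5 act as turn elements that bring C9 and C10 together, and high dilution suppresses dimers.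

Step 13
Reactants: 20 (S)-2-methylglycidol
Product: 21 (2R)-2-methyloxirane-2-carboxylic acid
Conditions: RuCl3·xH2O (cat.), NaIO4, CCl4/MeCN/H2O, rt (used fresh)
Reagents that add atoms: sodium periodate (oxygen source through RuO4), [Na+].[O-]I(=O)(=O)=O; water, O
Why: Sharpless RuO4 oxidation of a primary epoxy alcohol to the epoxy acid, which does not touch the quaternary stereocentre (the descriptor changes from S to R only through the CIP priorities).

Step 14
Reactants: 19 macrocyclic C9 alcohol; 21 epoxy acid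
Product: 23 methyl (1(10)E,4R,5S,6R,7R,8S,9S)-8-acetoxy-4,5-epoxy-9-{[(2R)-2-methyloxiran-2-yl]carbonyloxy}germacra-1(10),11(13)-dien-12,6-olid-14-oate (CNP0159450.1), via mixed anhydride 22 (not isolated)
Conditions: 21, 2,4,6-trichlorobenzoyl chloride, Et3N, THF, 0 °C; then 19, DMAP, toluene, rt
Reagents that add atoms: 2,4,6-trichlorobenzoyl chloride (its atoms appear only in intermediate 22), ClC(=O)c1c(Cl)cc(Cl)cc1Cl
Why: Yamaguchi esterification, in which DMAP transfers the epoxy acyl group from the mixed anhydride to the hindered allylic C9–OH with retention, and a short reaction time should limit acetyl migration from O8 to O9.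

Compound list
1 | (R)-2,3-O-isopropylideneglyceraldehyde [(4R)-2,2-dimethyl-1,3-dioxolane-4-carbaldehyde] | O=C[C@H]1COC(C)(C)O1 | starting material
2 | methyl acrylate | C=CC(=O)OC | starting material
3 | methyl 2-{[(4R)-2,2-dimethyl-1,3-dioxolan-4-yl](hydroxy)methyl}prop-2-enoate (both carbinol epimers) | C=C(C(=O)OC)C(O)[C@H]1COC(C)(C)O1 | intermediate
4 | methyl (2Z)-2-(bromomethyl)-3-[(4S)-2,2-dimethyl-1,3-dioxolan-4-yl]prop-2-enoate | BrC/C(C(=O)OC)=C\[C@H]1COC(C)(C)O1 | intermediate
5 | neryl acetate [(2Z)-3,7-dimethylocta-2,6-dien-1-yl acetate] | CC(C)=CCC/C(C)=C\COC(C)=O | starting material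
6 | (2Z)-3-methyl-6-oxohex-2-en-1-yl acetate | O=CCC/C(C)=C\COC(C)=O | intermediate
7 | methyl (triphenylphosphoranylidene)acetate | COC(=O)C=P(c1ccccc1)(c1ccccc1)c1ccccc1 | starting material
8 | methyl iodo(triphenylphosphoranylidene)acetate (iodo ylide, not isolated) | COC(=O)C(I)=P(c1ccccc1)(c1ccccc1)c1ccccc1 | intermediate
9 | methyl (2Z,6Z)-8-acetoxy-2-iodo-6-methylocta-2,6-dienoate | COC(=O)/C(I)=C/CC/C(C)=C\COC(C)=O | intermediate
10 | methyl (2Z,6Z)-8-hydroxy-2-iodo-6-methylocta-2,6-dienoate | COC(=O)/C(I)=C/CC/C(C)=C\CO | intermediate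
11 | methyl (2Z,6Z)-2-iodo-6-methyl-8-oxoocta-2,6-dienoate | COC(=O)/C(I)=C/CC/C(C)=C\C=O | intermediate
12 | dimethyl (2Z,6Z,8S,9S)-9-[(4S)-2,2-dimethyl-1,3-dioxolan-4-yl]-8-hydroxy-2-iodo-6-methyl-10-methylideneundeca-2,6-dienedioate | C=C(C(=O)OC)[C@@H]([C@@H](O)/C=C(C)\CC/C=C(I)/C(=O)OC)[C@H]1COC(C)(C)O1 | intermediate
13 | dimethyl (2Z,6R,7S,8R,9S)-9-[(4S)-2,2-dimethyl-1,3-dioxolan-4-yl]-6,7-epoxy-8-hydroxy-2-iodo-6-methyl-10-methylideneundec-2-enedioate | C=C(C(=O)OC)[C@@H]([C@@H](O)[C@@H]1O[C@]1(C)CC/C=C(I)/C(=O)OC)[C@H]1COC(C)(C)O1 | intermediate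
14 | methyl (2Z)-5-{(2R,3S)-3-[(2R,3R)-3-[(4S)-2,2-dimethyl-1,3-dioxolan-4-yl]-4-methylidene-5-oxooxolan-2-yl]-2-methyloxiran-2-yl}-2-iodopent-2-enoate (lactone acetonide, not isolated) | C=C1C(=O)O[C@@H]([C@@H]2O[C@]2(C)CC/C=C(I)/C(=O)OC)[C@H]1[C@H]1COC(C)(C)O1 | intermediate
15 | methyl (2Z)-5-{(2R,3S)-3-[(2R,3R)-3-[(1S)-1,2-dihydroxyethyl]-4-methylidene-5-oxooxolan-2-yl]-2-methyloxiran-2-yl}-2-iodopent-2-enoate | C=C1C(=O)O[C@@H]([C@@H]2O[C@]2(C)CC/C=C(I)/C(=O)OC)[C@H]1[C@H](O)CO | intermediate
16 | methyl (2Z)-5-{(2R,3S)-3-[(2R,3R)-3-[(4S)-2-methoxy-2-methyl-1,3-dioxolan-4-yl]-4-methylidene-5-oxooxolan-2-yl]-2-methyloxiran-2-yl}-2-iodopent-2-enoate (cyclic orthoacetate, both orthoester epimers, not isolated) | C=C1C(=O)O[C@@H]([C@@H]2O[C@]2(C)CC/C=C(I)/C(=O)OC)[C@H]1[C@H]1COC(C)(OC)O1 | intermediate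
17 | methyl (2Z)-5-{(2R,3S)-3-[(2R,3R)-3-[(1S)-1-acetoxy-2-hydroxyethyl]-4-methylidene-5-oxooxolan-2-yl]-2-methyloxiran-2-yl}-2-iodopent-2-enoate | C=C1C(=O)O[C@@H]([C@@H]2O[C@]2(C)CC/C=C(I)/C(=O)OC)[C@H]1[C@H](OC(C)=O)CO | intermediate
18 | methyl (2Z)-5-{(2R,3S)-3-[(2R,3S)-3-[(1S)-1-acetoxy-2-oxoethyl]-4-methylidene-5-oxooxolan-2-yl]-2-methyloxiran-2-yl}-2-iodopent-2-enoate | C=C1C(=O)O[C@@H]([C@@H]2O[C@]2(C)CC/C=C(I)/C(=O)OC)[C@H]1[C@H](OC(C)=O)C=O | intermediate
19 | methyl (1(10)E,4R,5S,6R,7R,8S,9S)-8-acetoxy-4,5-epoxy-9-hydroxygermacra-1(10),11(13)-dien-12,6-olid-14-oate | C=C1C(=O)O[C@@H]2[C@H]1[C@H](OC(C)=O)[C@@H](O)/C(C(=O)OC)=C\CC[C@@]1(C)O[C@@H]21 | intermediate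
20 | (S)-2-methylglycidol {[(2S)-2-methyloxiran-2-yl]methanol} | OC[C@@]1(C)CO1 | starting material
21 | (2R)-2-methyloxirane-2-carboxylic acid | OC(=O)[C@@]1(C)CO1 | intermediate
22 | (2R)-2-methyloxirane-2-carboxylic 2,4,6-trichlorobenzoic anhydride (not isolated) | O=C(OC(=O)[C@@]1(C)CO1)c1c(Cl)cc(Cl)cc1Cl | intermediate
23 | methyl (1(10)E,4R,5S,6R,7R,8S,9S)-8-acetoxy-4,5-epoxy-9-{[(2R)-2-methyloxiran-2-yl]carbonyloxy}germacra-1(10),11(13)-dien-12,6-olid-14-oate (CNP0159450.1) | C=C1C(=O)O[C@@H]2[C@H]1[C@H](OC(C)=O)[C@@H](OC(=O)[C@@]1(C)CO1)/C(C(=O)OC)=C\CC[C@@]1(C)O[C@@H]21 | target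

Total step count: 14
Longest linear sequence: 11 steps (steps 3–12 and 14, from neryl acetate)

Steps most likely to fail

Step 12. The ring closure may proceed with poor or reversed facial selectivity at the aldehyde (C10 adding to the Re face of C9), because the 1,2-induction from C8 has to operate inside a strained ten-membered transition state. The fallback sets the C9 centre by hydride delivery to a ketone instead of by the C–C bond formation. It sets out from 18: the same Ni/Cr closure would then give the C9-epimeric macrocyclic alcohol F1 (alone or mixed with 19). Oxidation with Dess–Martin periodinane would give the macrocyclic C9 ketone F2. Luche reduction (NaBH4, CeCl3·7H2O, MeOH, −78 °C) should bring hydride in anti to the C8–OAc bond (Felkin–Anh, which for hydride is the 8,9-syn outcome), and the route is rejoined at 19.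

Step 7. The allylindium may react through the non-chelated conformer, that is on the π-face anti to the C8–O bond, which would keep the 6,7-syn relationship but invert C6 and C7 together relative to C8. The fallback turns this sense to use and corrects C8 afterwards by inversion. It sets out from 11, with (S)-2,3-O-isopropylideneglyceraldehyde in place of 1. Steps 1 and 2 would give the enantiomeric Baylis–Hillman alcohol F3 and the (4R)-dioxolanyl allyl bromide F4. Indium allylation of 11 would give the C8-epimeric hydroxy ester F5 with the required C6 and C7. Epoxidation as in step 8 would give the C8-epimeric epoxide F6, and the conditions of step 9 would lead through the C8-epimeric lactone acetonide F7 to the C8-epimeric diol F8. TBSCl and imidazole would silylate the primary hydroxyl to give the silyl ether F9. Mitsunobu reaction with acetic acid (PPh3, DIAD) would invert C8 and install the acetate, giving the (8S)-acetate silyl ether F10. HF·pyridine removes the silyl group, and the route is rejoined at 17.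

Step 9. Once the C8 hydroxyl is unmasked the 4,5-epoxide may be opened under the acidic conditions, by 5-exo attack of O8 on C5 to a tetrahydrofuran or by solvolysis at C4. The fallback postpones the epoxidation until the C8 oxygen is acylated, so that no free γ-hydroxyl ever faces the epoxide under acid. It sets out from 12: TsOH in MeOH would lactonise and remove the acetonide in one operation to give the alkene lactone diol F11. Trimethyl orthoacetate and PPTS, then water, would give through the cyclic orthoacetate F12 the alkene lactone 8-acetate F13. Epoxidation of the C4=C5 alkene with mCPBA rejoins the route at 17. Its face selectivity would then rest on A1,3 strain (H6 in the alkene plane) and on shielding of one face by the C7 substituent, not on hydroxyl delivery.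

Further compounds
F1 | step 12 | C9 epimer of 19, methyl (1(10)E,4R,5S,6R,7R,8S,9R)-8-acetoxy-4,5-epoxy-9-hydroxygermacra-1(10),11(13)-dien-12,6-olid-14-oate | C=C1C(=O)O[C@@H]2[C@H]1[C@H](OC(C)=O)[C@H](O)/C(C(=O)OC)=C\CC[C@@]1(C)O[C@@H]21
F2 | step 12 | macrocyclic C9 ketone, methyl 8-acetoxy-4,5-epoxy-9-oxogermacra-1(10),11(13)-dien-12,6-olid-14-oate | C=C1C(=O)O[C@@H]2[C@H]1[C@H](OC(C)=O)C(=O)/C(C(=O)OC)=C\CC[C@@]1(C)O[C@@H]21
F3 | step 7 | methyl 2-{[(4S)-2,2-dimethyl-1,3-dioxolan-4-yl](hydroxy)methyl}prop-2-enoate (both carbinol epimers) | C=C(C(=O)OC)C(O)[C@@H]1COC(C)(C)O1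
F4 | step 7 | methyl (2Z)-2-(bromomethyl)-3-[(4R)-2,2-dimethyl-1,3-dioxolan-4-yl]prop-2-enoate | BrC/C(C(=O)OC)=C\[C@@H]1COC(C)(C)O1
F5 | step 7 | C8 epimer of 12 (dioxolane centre inverted) | C=C(C(=O)OC)[C@@H]([C@@H](O)/C=C(C)\CC/C=C(I)/C(=O)OC)[C@@H]1COC(C)(C)O1
F6 | step 7 | C8 epimer of 13 | C=C(C(=O)OC)[C@@H]([C@@H](O)[C@@H]1O[C@]1(C)CC/C=C(I)/C(=O)OC)[C@@H]1COC(C)(C)O1
F7 | step 7 | C8 epimer of 14 (not isolated) | C=C1C(=O)O[C@@H]([C@@H]2O[C@]2(C)CC/C=C(I)/C(=O)OC)[C@H]1[C@@H]1COC(C)(C)O1
F8 | step 7 | C8 epimer of 15, the (1R)-1,2-dihydroxyethyl lactone | C=C1C(=O)O[C@@H]([C@@H]2O[C@]2(C)CC/C=C(I)/C(=O)OC)[C@H]1[C@@H](O)CO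
F9 | step 7 | primary TBS ether of F8 | C=C1C(=O)O[C@@H]([C@@H]2O[C@]2(C)CC/C=C(I)/C(=O)OC)[C@H]1[C@@H](O)CO[Si](C)(C)C(C)(C)C
F10 | step 7 | (8S)-acetate with primary TBS ether (TBS ether of 17) | C=C1C(=O)O[C@@H]([C@@H]2O[C@]2(C)CC/C=C(I)/C(=O)OC)[C@H]1[C@H](OC(C)=O)CO[Si](C)(C)C(C)(C)C
F11 | step 9 | alkene lactone diol, methyl (2Z,6Z)-7-{(2S,3R)-3-[(1S)-1,2-dihydroxyethyl]-4-methylidene-5-oxooxolan-2-yl}-2-iodo-6-methylhepta-2,6-dienoate | C=C1C(=O)O[C@@H](/C=C(C)\CC/C=C(I)/C(=O)OC)[C@H]1[C@H](O)CO
F12 | step 9 | cyclic orthoacetate of F11 (not isolated) | C=C1C(=O)O[C@@H](/C=C(C)\CC/C=C(I)/C(=O)OC)[C@H]1[C@H]1COC(C)(OC)O1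
F13 | step 9 | alkene lactone 8-acetate, the C4=C5 alkene corresponding to 17 | C=C1C(=O)O[C@@H](/C=C(C)\CC/C=C(I)/C(=O)OC)[C@H]1[C@H](OC(C)=O)CO
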